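## Retrosynthetic overview

1. The only ring to be built is the 22-membered macrocycle; rings A and B are bought as arenes. It is closed last, at the diaryl ether bond between the ring-A oxygen and C4 of ring B, in one operation from an open-chain precursor: fluoride-triggered double desilylation followed by intramolecular SNAr.
2. Enabling feature: the ether carbon C4 of ring B, flanked by the oxygenated carbons C3 and C5, is para to ring-B C1, which carries the carbinol carbon. At the ketone oxidation level this para-acyl group makes a C4–F bond an SNAr acceptor, and its later reduction removes the activator and sets the stereocenter. Ring A is a 5-alkylresorcinol whose two oxygens are equivalent, so either one closes the same ring.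
3. The seco-ketone is cut at the Z-alkene (C8=C9, Wittig) into a ring-B keto-aldehyde and a ring-A phosphonium salt.
4. Ring-B fragment: 2-fluororesorcinol, MOM protection, C–H borylation at C5, acylative Suzuki coupling, oxidative cleavage. Ring-A fragment: 5-bromoresorcinol, silylation, B-alkyl Suzuki coupling, phosphonium salt.
5. Endgame: MOM removal at the ketone stage, then asymmetric transfer hydrogenation to the R carbinol.

Key step: step 9

Remark: the carbinol carbon of the target is R (O > ring B > CH2 > H). Chain carbons are numbered C1 (carbinol, on ring B) to C14 (benzylic CH2 on ring A). Ring B is numbered from the chain-bearing carbon (C1; ether carbon C4). Ring A is numbered from the ether carbon (C1; chain on C3, free OH on C5).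

## Route

Step 1
Reactants: 1 2-fluorobenzene-1,3-diol
Product: 2 2-fluoro-1,3-bis(methoxymethoxy)benzene
Conditions: MOMCl (2.6 equiv), i-Pr2NEt (3.5 equiv), CH2Cl2, 0 °C to rt
Reagents that add atoms: chloromethyl methyl ether (MOMCl), COCCl
Why: Base-mediated O-alkylation of both phenols (acetal-type protection) should be clean, and the MOM acetals tolerate every basic, organometallic and oxidative step up to step 10.

Step 2
Reactants: 2 2-fluoro-1,3-bis(methoxymethoxy)benzene
Product: 3 2-[4-fluoro-3,5-bis(methoxymethoxy)phenyl]-4,4,5,5-tetramethyl-1,3,2-dioxaborolane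
Conditions: [Ir(OMe)(cod)]2 (1.5 mol%), 4,4'-di-tert-butyl-2,2'-bipyridine (3 mol%), B2pin2 (1.0 equiv), THF, 70 °C
Reagents that add atoms: bis(pinacolato)diboron, CC1(C)OB(OC1(C)C)B1OC(C)(C)C(C)(C)O1
Why: Sterically governed iridium-catalysed aromatic C–H borylation should occur only at C5, the one ring C–H with no ortho substituent, which is the carbon para to fluorine that must carry the chain.

Step 3
Reactants: 3 2-[4-fluoro-3,5-bis(methoxymethoxy)phenyl]-4,4,5,5-tetramethyl-1,3,2-dioxaborolane; 4 non-8-enoic acid
Product: 6 1-[4-fluoro-3,5-bis(methoxymethoxy)phenyl]non-8-en-1-one, via non-8-enoyl chloride 5 (not isolated)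
Conditions: 4, (COCl)2, cat. DMF, CH2Cl2, rt, evaporation; then 3, Pd(PPh3)4 (5 mol%), K3PO4·H2O, toluene, 80 °C
Reagents that add atoms: none
Why: Acylative Suzuki–Miyaura coupling (oxidative addition of zerovalent palladium into the C–Cl bond of acyl chloride 5, transmetalation from the boronate, reductive elimination) should give the aryl ketone directly, with the remote terminal alkene and the C–F bond inert.

Step 4
Reactants: 6 1-[4-fluoro-3,5-bis(methoxymethoxy)phenyl]non-8-en-1-one
Product: 8 8-[4-fluoro-3,5-bis(methoxymethoxy)phenyl]-8-oxooctanal, via the racemic 8,9-diol 7 (not isolated)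
Conditions: OsO4 (2 mol%), NaIO4 (4 equiv), 2,6-lutidine, 1,4-dioxane/H2O 3:1, rt
Reagents that add atoms: osmium tetroxide, O=[Os](=O)(=O)=O (transfers the oxygen); sodium periodate, [Na+].[O-]I(=O)(=O)=O (terminal oxidant)
Why: Lemieux–Johnson oxidation (catalytic dihydroxylation of the terminal alkene, then periodate glycol cleavage) should excise the terminal CH2 as formaldehyde and leave the aryl ketone and acetals untouched, 2,6-lutidine suppressing over-oxidation.

Step 5
Reactants: 9 5-bromobenzene-1,3-diol
Product: 10 1-bromo-3,5-bis(triisopropylsilyloxy)benzene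
Conditions: TIPSCl (2.4 equiv), imidazole (5 equiv), DMF, rt
Reagents that add atoms: chlorotriisopropylsilane (TIPSCl), CC(C)[Si](Cl)(C(C)C)C(C)C
Why: Imidazole-promoted silylation of both phenols should give bis(silyl ether) 10, stable to the following basic steps yet cleaved by fluoride in the key step.

Step 6
Reactants: 10 1-bromo-3,5-bis(triisopropylsilyloxy)benzene; 11 6-chlorohex-1-ene
Product: 13 1-(6-chlorohexyl)-3,5-bis(triisopropylsilyloxy)benzene, via 9-(6-chlorohexyl)-9-borabicyclo[3.3.1]nonane 12 (not isolated)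
Conditions: 11, 9-BBN, THF, rt; then 10, PdCl2(dppf) (3 mol%), K3PO4 (3 M aq.), DMF, 50 °C
Reagents that add atoms: none
Why: Anti-Markovnikov hydroboration of the terminal alkene followed by B-alkyl Suzuki–Miyaura coupling should join the sp3 chain to ring A, the primary C–Cl bond being inert to the palladium catalyst.

Step 7
Reactants: 13 1-(6-chlorohexyl)-3,5-bis(triisopropylsilyloxy)benzene
Product: 15 {6-[3,5-bis(triisopropylsilyloxy)phenyl]hexyl}triphenylphosphonium iodide, via the alkyl iodide 14 (not isolated)
Conditions: NaI (1.5 equiv), PPh3 (1.5 equiv), MeCN, reflux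
Reagents that add atoms: triphenylphosphine, c1ccccc1P(c1ccccc1)c1ccccc1; sodium iodide, [Na+].[I-]
Why: In situ Finkelstein exchange and SN2 quaternisation of triphenylphosphine by the primary iodide should give the Wittig salt.

Step 8
Reactants: 15 {6-[3,5-bis(triisopropylsilyloxy)phenyl]hexyl}triphenylphosphonium iodide; 8 8-[4-fluoro-3,5-bis(methoxymethoxy)phenyl]-8-oxooctanal
Product: 17 (Z)-1-[4-fluoro-3,5-bis(methoxymethoxy)phenyl]-14-[3,5-bis(triisopropylsilyloxy)phenyl]tetradec-8-en-1-one, via the phosphonium ylide 16 (not isolated)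
Conditions: 15 (1.1 equiv), NaN(SiMe3)2 (1.05 equiv), THF, 0 °C; then 8, −78 °C to −20 °C
Reagents that add atoms: none
Why: Wittig olefination of the non-stabilised ylide under lithium-free, kinetically controlled conditions should give the Z-alkene (C8=C9), and at −78 °C the aldehyde should react far faster than the deactivated, hindered aryl ketone.

Step 9
Reactants: 17 (Z)-1-[4-fluoro-3,5-bis(methoxymethoxy)phenyl]-14-[3,5-bis(triisopropylsilyloxy)phenyl]tetradec-8-en-1-one
Product: 19 macrocyclic ketone (11Z)-1^5-hydroxy-3^2,3^6-bis(methoxymethoxy)-2-oxa-1(1,3),3(1,4)-dibenzenacycloheptadecaphan-11-en-4-one (22-membered ring: ring-A C1–O–ring-B C4; ring-B C1–CO–(CH2)6–CH=CH–(CH2)5–ring-A C3; ring-A C5–OH), via the dicesium bisphenoxide 18 (not isolated)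
Conditions: CsF (5 equiv), DMSO, 110 °C, 17 added by syringe pump over 12 h (final 2 mM); then 0.5 M HCl, 0 °C
Reagents that add atoms: none
Why: Fluoride cleaves both aryl silyl ethers to bisphenoxide 18, one oxygen of which adds to C4 of ring B para to the ketone; the negative charge of the σ-adduct is delocalised onto the carbonyl oxygen and loss of fluoride restores aromaticity (addition–elimination SNAr). The closest known reaction type is the intramolecular SNAr macroetherification of phenoxides with activated aryl fluorides used for macrocyclic diaryl ethers, combined with the fluoride unmasking of aryl silyl ethers used in the silyl-ether variant of poly(aryl ether ketone) synthesis. The single ring closed is the 22-membered macrocycle, by attack of a phenoxide oxygen on an sp2 ring carbon with the breaking C–F bond outside the new ring (exo-type macrocyclisation); no stereocenter is formed and the Z-alkene is not touched. Ring closure over oligomerisation should be secured by slow addition at high dilution, and O- over C-arylation is inherent to a hard phenoxide attacking an aryl fluoride. No regiochemical question arises, because the two ring-A oxygens are equivalent by local symmetry and C4–F is the only activated position of ring B; the phenoxide left over cannot reach a second electrophile within the ring. The flanking MOM ethers are inductively withdrawing acetals and fluoride is the smallest nucleofuge, so the di-ortho-substituted carbon should remain accessible.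

Step 10
Reactants: 19 macrocyclic ketone (bis-MOM ether)
Product: 20 (11Z)-1^5,3^2,3^6-trihydroxy-2-oxa-1(1,3),3(1,4)-dibenzenacycloheptadecaphan-11-en-4-one (macrocyclic triphenol ketone)
Conditions: HCl (3 M aq.), MeOH/THF, 45 °C
Reagents that add atoms: none
Why: Acid-catalysed transacetalisation (MOM cleavage to dimethoxymethane) should free the two ring-B phenols while ketone, diaryl ether and Z-alkene are stable, and it is placed before the reduction so that no acid-labile benzylic stereocenter is exposed to acid.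

Step 11
Reactants: 20 macrocyclic triphenol ketone
Product: 21 (4R,11Z)-2-oxa-1(1,3),3(1,4)-dibenzenacycloheptadecaphan-11-ene-1^5,3^2,3^6,4-tetrol (target CNP0316989.2)
Conditions: RuCl(p-cymene)[(R,R)-TsDPEN] (2 mol%), HCO2H/Et3N 5:2, DMF, 40 °C
Reagents that add atoms: none
Why: Noyori asymmetric transfer hydrogenation should set the only stereocenter: the (R,R)-TsDPEN ligand, through the CH/π contact between the cymene ligand and ring B in the six-membered hydride-transfer transition state, directs hydride to the face that gives the R carbinol (the sense of acetophenone to (R)-1-phenylethanol), with the isolated alkene and the phenols untouched.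

## Compound list

1 | 2-fluorobenzene-1,3-diol | Oc1cccc(O)c1F | starting material
2 | 2-fluoro-1,3-bis(methoxymethoxy)benzene | COCOc1cccc(OCOC)c1F | intermediate
3 | 2-[4-fluoro-3,5-bis(methoxymethoxy)phenyl]-4,4,5,5-tetramethyl-1,3,2-dioxaborolane | COCOc1cc(cc(OCOC)c1F)B1OC(C)(C)C(C)(C)O1 | intermediate
4 | non-8-enoic acid | C=CCCCCCCC(=O)O | starting material
5 | non-8-enoyl chloride | C=CCCCCCCC(=O)Cl | intermediate (not isolated)
6 | 1-[4-fluoro-3,5-bis(methoxymethoxy)phenyl]non-8-en-1-one | C=CCCCCCCC(=O)c1cc(OCOC)c(F)c(OCOC)c1 | intermediate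
7 | 1-[4-fluoro-3,5-bis(methoxymethoxy)phenyl]-8,9-dihydroxynonan-1-one (racemic) | OCC(O)CCCCCCC(=O)c1cc(OCOC)c(F)c(OCOC)c1 | intermediate (not isolated)
8 | 8-[4-fluoro-3,5-bis(methoxymethoxy)phenyl]-8-oxooctanal | O=CCCCCCCC(=O)c1cc(OCOC)c(F)c(OCOC)c1 | intermediate
9 | 5-bromobenzene-1,3-diol | Oc1cc(O)cc(Br)c1 | starting material
10 | 1-bromo-3,5-bis(triisopropylsilyloxy)benzene | CC(C)[Si](Oc1cc(Br)cc(O[Si](C(C)C)(C(C)C)C(C)C)c1)(C(C)C)C(C)C | intermediate
11 | 6-chlorohex-1-ene | C=CCCCCCl | starting material
12 | 9-(6-chlorohexyl)-9-borabicyclo[3.3.1]nonane | ClCCCCCCB1C2CCCC1CCC2 | intermediate (not isolated)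
13 | 1-(6-chlorohexyl)-3,5-bis(triisopropylsilyloxy)benzene | ClCCCCCCc1cc(O[Si](C(C)C)(C(C)C)C(C)C)cc(O[Si](C(C)C)(C(C)C)C(C)C)c1 | intermediate
14 | 1-(6-iodohexyl)-3,5-bis(triisopropylsilyloxy)benzene | ICCCCCCc1cc(O[Si](C(C)C)(C(C)C)C(C)C)cc(O[Si](C(C)C)(C(C)C)C(C)C)c1 | intermediate (not isolated)
15 | {6-[3,5-bis(triisopropylsilyloxy)phenyl]hexyl}triphenylphosphonium iodide | [I-].c1ccccc1[P+](CCCCCCc1cc(O[Si](C(C)C)(C(C)C)C(C)C)cc(O[Si](C(C)C)(C(C)C)C(C)C)c1)(c1ccccc1)c1ccccc1 | intermediate
16 | {6-[3,5-bis(triisopropylsilyloxy)phenyl]hexylidene}triphenylphosphorane | c1ccccc1P(=CCCCCCc1cc(O[Si](C(C)C)(C(C)C)C(C)C)cc(O[Si](C(C)C)(C(C)C)C(C)C)c1)(c1ccccc1)c1ccccc1 | intermediate (not isolated)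
17 | (Z)-1-[4-fluoro-3,5-bis(methoxymethoxy)phenyl]-14-[3,5-bis(triisopropylsilyloxy)phenyl]tetradec-8-en-1-one | O=C(CCCCCC/C=C\CCCCCc1cc(O[Si](C(C)C)(C(C)C)C(C)C)cc(O[Si](C(C)C)(C(C)C)C(C)C)c1)c1cc(OCOC)c(F)c(OCOC)c1 | intermediate
18 | dicesium 5-{(Z)-14-[4-fluoro-3,5-bis(methoxymethoxy)phenyl]-14-oxotetradec-6-en-1-yl}benzene-1,3-bis(olate) | [Cs+].[Cs+].[O-]c1cc([O-])cc(CCCCC/C=C\CCCCCCC(=O)c2cc(OCOC)c(F)c(OCOC)c2)c1 | intermediate (not isolated)
19 | (11Z)-1^5-hydroxy-3^2,3^6-bis(methoxymethoxy)-2-oxa-1(1,3),3(1,4)-dibenzenacycloheptadecaphan-11-en-4-one | Oc1cc2cc(c1)Oc1c(OCOC)cc(cc1OCOC)C(=O)CCCCCC/C=C\CCCCC2 | intermediate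
20 | (11Z)-1^5,3^2,3^6-trihydroxy-2-oxa-1(1,3),3(1,4)-dibenzenacycloheptadecaphan-11-en-4-one | Oc1cc2cc(c1)Oc1c(O)cc(cc1O)C(=O)CCCCCC/C=C\CCCCC2 | intermediate
21 | (4R,11Z)-2-oxa-1(1,3),3(1,4)-dibenzenacycloheptadecaphan-11-ene-1^5,3^2,3^6,4-tetrol (CNP0316989.2) | Oc1cc2cc(c1)Oc1c(O)cc(cc1O)[C@H](O)CCCCCC/C=C\CCCCC2 | target

## Step count and risks

Total step count: 11. Longest linear sequence: 8 steps (steps 1, 2, 3, 4, 8, 9, 10, 11).

Steps most likely to fail:

Step 9. One para-acyl group has to activate a carbon flanked by two alkoxy groups, so the ring closure may be slow enough for intermolecular etherification and enolate condensation to overtake it. Fallback: close the same O–C4 bond by copper-catalysed Ullmann macrocyclisation of the bromo analogue. It sets out from phosphonium salt 15 and purchased methyl 4-bromo-3,5-dihydroxybenzoate F1. MOMCl/i-Pr2NEt should give methyl 4-bromo-3,5-bis(methoxymethoxy)benzoate F2. MeNHOMe·HCl with LiN(SiMe3)2 (THF, −10 °C) should give the Weinreb amide 4-bromo-N-methoxy-3,5-bis(methoxymethoxy)-N-methylbenzamide F3. Oct-7-en-1-ylmagnesium bromide F4 (from 8-bromooct-1-ene and Mg, THF) should add once to give 1-[4-bromo-3,5-bis(methoxymethoxy)phenyl]non-8-en-1-one F5. OsO4/NaIO4 as in step 4, via the 8,9-diol F6, should give 8-[4-bromo-3,5-bis(methoxymethoxy)phenyl]-8-oxooctanal F7. Wittig reaction with ylide 16 as in step 8 should give the Z-configured bromo seco-ketone F8, and TBAF (THF, 0 °C) the free resorcinol F9. CuI (20 mol%), N,N-dimethylglycine, Cs2CO3, 1,4-dioxane, 100 °C, 2 mM should then close the ring, and the fallback comes back to the route at macrocyclic ketone 19.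

Step 3. Transmetalation from the pinacol boronate may be sluggish while the aliphatic acyl chloride is lost to hydrolysis or ketene formation. Fallback: form the aryl–carbonyl bond with reversed polarity by Weinreb ketone synthesis. It sets out from boronate 3 and acid 4. CuBr2 in MeOH/H2O at 80 °C (bromodeboronation) should convert 3 into 5-bromo-2-fluoro-1,3-bis(methoxymethoxy)benzene F10. Acid 4 with carbonyldiimidazole and MeNHOMe·HCl should give N-methoxy-N-methylnon-8-enamide F11. Bromine–lithium exchange of F10 (n-BuLi, THF, −78 °C) should give [4-fluoro-3,5-bis(methoxymethoxy)phenyl]lithium F12, which adds once to F11. After NH4Cl work-up the fallback comes back to the route at ketone 6.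

Step 11. The three free phenols may bind the ruthenium catalyst or limit solubility, giving poor turnover or eroded facial selectivity. Fallback: reduce one step earlier by Corey–Bakshi–Shibata reduction of the protected ketone and remove the acetals afterwards under non-ionising conditions. It sets out from macrocyclic ketone 19. (S)-2-methyl-CBS-oxazaborolidine (20 mol%) with catecholborane (toluene, −78 °C; the borane does not hydroborate the isolated alkene at this temperature) should give the R alcohol (4R,11Z)-3^2,3^6-bis(methoxymethoxy)-2-oxa-1(1,3),3(1,4)-dibenzenacycloheptadecaphan-11-ene-1^5,4-diol F13. TMSOTf/2,2'-bipyridyl (MeCN, 0 °C), then water, should remove both aryl MOM groups without ionising the benzylic alcohol, and the fallback comes back to the route at target 21.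

## Further compounds

F1 | step 9 | methyl 4-bromo-3,5-dihydroxybenzoate | COC(=O)c1cc(O)c(Br)c(O)c1
F2 | step 9 | methyl 4-bromo-3,5-bis(methoxymethoxy)benzoate | COCOc1cc(cc(OCOC)c1Br)C(=O)OC
F3 | step 9 | 4-bromo-N-methoxy-3,5-bis(methoxymethoxy)-N-methylbenzamide | COCOc1cc(cc(OCOC)c1Br)C(=O)N(C)OC
F4 | step 9 | oct-7-en-1-ylmagnesium bromide | C=CCCCCCC[Mg]Br
F5 | step 9 | 1-[4-bromo-3,5-bis(methoxymethoxy)phenyl]non-8-en-1-one | C=CCCCCCCC(=O)c1cc(OCOC)c(Br)c(OCOC)c1
F6 | step 9 | 1-[4-bromo-3,5-bis(methoxymethoxy)phenyl]-8,9-dihydroxynonan-1-one (racemic) | OCC(O)CCCCCCC(=O)c1cc(OCOC)c(Br)c(OCOC)c1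
F7 | step 9 | 8-[4-bromo-3,5-bis(methoxymethoxy)phenyl]-8-oxooctanal | O=CCCCCCCC(=O)c1cc(OCOC)c(Br)c(OCOC)c1
F8 | step 9 | (Z)-1-[4-bromo-3,5-bis(methoxymethoxy)phenyl]-14-[3,5-bis(triisopropylsilyloxy)phenyl]tetradec-8-en-1-one | O=C(CCCCCC/C=C\CCCCCc1cc(O[Si](C(C)C)(C(C)C)C(C)C)cc(O[Si](C(C)C)(C(C)C)C(C)C)c1)c1cc(OCOC)c(Br)c(OCOC)c1
F9 | step 9 | (Z)-1-[4-bromo-3,5-bis(methoxymethoxy)phenyl]-14-(3,5-dihydroxyphenyl)tetradec-8-en-1-one | O=C(CCCCCC/C=C\CCCCCc1cc(O)cc(O)c1)c1cc(OCOC)c(Br)c(OCOC)c1
F10 | step 3 | 5-bromo-2-fluoro-1,3-bis(methoxymethoxy)benzene | COCOc1cc(Br)cc(OCOC)c1F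
F11 | step 3 | N-methoxy-N-methylnon-8-enamide | C=CCCCCCCC(=O)N(C)OC
F12 | step 3 | [4-fluoro-3,5-bis(methoxymethoxy)phenyl]lithium | [Li]c1cc(OCOC)c(F)c(OCOC)c1
F13 | step 11 | (4R,11Z)-3^2,3^6-bis(methoxymethoxy)-2-oxa-1(1,3),3(1,4)-dibenzenacycloheptadecaphan-11-ene-1^5,4-diol | Oc1cc2cc(c1)Oc1c(OCOC)cc(cc1OCOC)[C@H](O)CCCCCC/C=C\CCCCC2
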